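The rate constants were drawn at random within sensible limits; the rest is arithmetic.

4 questions stand on these flasks, and we answer them through the part of the capture by first nucleophile that is left as target.

- the best flask by share of target in target plus other capture product; "all alike" if 1.5 percentage points covers them all (birch / maple / oak / all alike)
- share of target in target plus other capture product at the end, birch
- share of target in target plus other capture product at the end, maple
- share of target in target plus other capture product at the end, oak

    substrate → intermediate (k1 = 0.0824 s⁻¹)
    first nucleophile + intermediate → target (k2 = 58.5 L mol⁻¹ s⁻¹)
    second nucleophile + intermediate → other capture product (k3 = 10.7 L mol⁻¹ s⁻¹)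
    intermediate → solvolysis product (k4 = 1.21 s⁻¹)
    target ⇌ isomer of the product (K5 = 0.932, k5 = 0.00721 s⁻¹)
    second nucleophile + protic impurity → quenched reagent (k6 = 0.0736 L mol⁻¹ s⁻¹)
    solid first nucleophile ⇌ first nucleophile, rate k7*(cs7 - [first nucleophile]) while solid is left; crystals form when [first nucleophile] > cs7 (cs7 = 20 mM, k7 = 0.00105 s⁻¹)

| setting | birch | maple | oak |
|---|---|---|---|
| substrate | 0.025 M | 0.025 M (fed, over 12 min) | 0.025 M |
| second nucleophile | 0.0500 M | 0.0500 M | 0.0500 M (fed, over 12 min) |
| protic impurity | 0.0250 M | 0.0250 M | 0.0250 M |
| solid first nucleophile | 0.125 M | 0.125 M | 0.125 M |
| time | 1.0 h | 1.0 h | 1.0 h |
| remark | everything together at the start | all else is in the flask from the start; the feed brings no volume worth counting | all else is in the flask from the start; the feed brings no volume worth counting |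

- given per volume of solution although it is solid: solid first nucleophile
- at the start none of the solid first nucleophile is in solution
- run time (birch): 1.0 h

Capture by first nucleophile makes a pool, target plus isomer of the product, counted as a fraction of the charge. The forward half-life of step 5, 1.6 min, is short against the run of 1.0 h, so we take the pool as equilibrated. The fraction left as target is then one over one plus the equilibrium constant, 51.8%, the kept fraction. With r as the pool over the other capture product, the share asked is kept r over one plus kept r. What remains to find is r, and the selectivity factor of the two captures is 5.47.

In oak, substrate reacts in a burst of half-life 0.14 min, and intermediate leaves faster by step 4 than it forms by step 1, so it follows the substrate left. Both nucleophiles rise from zero: over the feed time, dissolving would supply 0.605 of the substrate charge and the feed brings 2.00. With nothing subtracted, r is 1.65, and our ceiling is 46.1%. If intermediate consumes first nucleophile at its opening strength throughout, r falls to 0.749, and our floor is 27.9%. We commit to the middle r, 1.20, which gives 38.3%.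

In birch, we hold second nucleophile at its charge through the burst and let first nucleophile rise at its opening rate for the mean life of substrate. The total loss rate of intermediate divides both captures alike and cancels in the ratio, so r is 0.0279 and the share 1.42%. For maple we read mid-feed, subtracting half the impurity charge from second nucleophile: r is 0.918 and the share 32.2%. Our best flask is oak.

The forecast gives 1.4% for birch, 29% for maple and 41% for oak, with oak best, and says that “the target then equilibrates with its isomer”. Its oak figure lies inside our bracket, higher than our middle.

The simulation gives 1.34% for birch, 29.6% for maple and 40.9% for oak, with oak best. Oak read at 10.0 h still gives 40.9%. Dividing the oak odds by the kept fraction gives r = 1.34, within the bracket. The same step on maple makes the pool 0.812 times its other capture product, which stands at 19.0% of the substrate charged.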